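**Plan** (pinane atoms: C1/C5 bridgeheads, C2 spiro carbon, C3, C4, C6 = CMe2, C7 = CH2 bridge; primed atoms = chromene part)

1. Cuts: O1'–C2 and C3'–C4' (retro hetero-Diels–Alder) and C4'=C4a' (retro Knoevenagel) lead to (1R,5R)-β-pinene, isobutyraldehyde and syncarpic acid. C2=CH2 goes back to the ketone. The C3 methylene is then excised from ring C1–C2–C3–C4–C5–C7, C5–C7 and C1–C6 are cut (retro crossed [2+2]), and finally the two acyl bonds at C2.
2. Forward: an open-chain C8 dienone is made first. One photochemical step then builds the cyclobutane and both five-membered rings of a bicyclo[2.1.1]hexanone. A one-carbon ring enlargement (5 to 6) gives the pinane nucleus. Methylenation follows, and a three-component domino reaction closes the dihydropyran and sets the spiro centre.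
3. Enabling feature: C3 is an unsubstituted CH2 between C4 and C2, and C2 can be a carbonyl carbon at that stage. The other neighbour of C2 is the cyclobutane bridgehead C1, a poor migrating group. The rule of five makes the [2.1.1] skeleton, not the [3.1.1] skeleton, the accessible photoproduct, and its extra strain drives a single CH2 insertion.
4. Stereochemistry: the relative configuration at C1/C5 follows from the geometry of the [2+2]. The absolute configuration comes from covalent resolution with an (S)-sulfoximine that also serves as the methylenation reagent. C2 is set by attack anti to the gem-dimethyl bridge. C4' is set by the heterodiene face used, and its epimer is removed by chromatography.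

Key step: step 3

Remark: the pinane unit of the target corresponds to (1R,5R)-(+)-β-pinene. Compounds 4–7 are racemates, and their SMILES show the enantiomer that is carried into the target.

Step 1
Reactants: 1 1-chloro-3-methylbut-2-ene (prenyl chloride); 2 tributyl(vinyl)stannane
Product: 3 6-methylhepta-1,5-dien-3-one
Conditions: CO (3 atm), Pd2(dba)3 (2.5 mol %), PPh3 (10 mol %), THF, 50 °C
Reagents that add atoms: carbon monoxide, [C-]#[O+]
Why: Carbonylative Stille coupling: zerovalent palladium should insert into the allylic C–Cl bond, take up CO at the unsubstituted allyl terminus and pass the acyl group to the vinylstannane, which gives the β,γ-unsaturated vinyl ketone without a stereocentre and without touching the trisubstituted alkene.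

Step 2
Reactants: 3 6-methylhepta-1,5-dien-3-one
Product: 4 (±)-5,5-dimethylbicyclo[2.1.1]hexan-2-one
Conditions: hν (medium-pressure Hg lamp, Pyrex filter, λ > 300 nm), pentane (0.01 M), rt
Reagents that add atoms: none
Why: Intramolecular crossed [2+2] enone–alkene photocycloaddition of a 1,5-hexadien-3-one: the rule of five directs the first bond to C5–C7 (a five-membered 1,4-diradical with an α-acyl and a tertiary radical centre) and collapse at C1–C6 closes the cyclobutane, so both bridgeheads arise in the only relative configuration the bicycle allows, as a racemate.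

Step 3
Reactants: 4 (±)-5,5-dimethylbicyclo[2.1.1]hexan-2-one
Product: 7 (±)-6,6-dimethylbicyclo[3.1.1]heptan-2-one (nopinone), via α-silyl ketone 5 (not isolated), via silyl enol ether 6 (not isolated)
Conditions: TMSCHN2, Sc(OTf)3 (10 mol %), toluene, −20 °C to rt; then 1 M HCl, THF, rt
Reagents that add atoms: (trimethylsilyl)diazomethane, C[Si](C)(C)C=[N+]=[N-]
Why: Sc(OTf)3 activates the strained carbonyl of 4, the diazo carbon adds from the face of the CH2 bridge, and loss of N2 from the tetrahedral diazonium adduct is coupled to a 1,2-shift of the ring methylene (the later C4) onto the new carbon (the later C3), giving 5, which passes by C-to-O silyl shift into 6 and is hydrolysed to 7. The closest known reaction type is the Tiffeneau–Demjanov-type (Büchner–Curtius–Schlotterbeck) one-carbon homologation of strained cyclic ketones with TMSCHN2 under Sc(OTf)3 catalysis. No ring is closed: the inserted carbon lengthens the two-carbon bridge to three, so the five-membered ring made of C1, C2, C4, C5 and C7 becomes the six-membered ring C1–C2–C3–C4–C5–C7, its gem-dimethyl counterpart grows in the same way, and the cyclobutane stays intact. No stereocentre is created in 7, and both bridgeheads are spectators that keep their configuration. The step needs methylene rather than bridgehead migration, which is secured by the general preference of diazoalkane insertions for the less substituted carbon, by the high s-character of the cyclobutane bridgehead bond, and by the silyl group avoiding the bridgehead side in the reactive rotamer. It also needs a single insertion, which is secured because 4 is more strained and less shielded than 7 and because the product is masked in the flask as enol silane 6.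

Step 4
Reactants: 7 (±)-nopinone; 8 (S)-N,S-dimethyl-S-phenylsulfoximine
Product: 10 (1S,2S,5R)-6,6-dimethyl-2-{[(S)-N-methyl-S-phenylsulfonimidoyl]methyl}bicyclo[3.1.1]heptan-2-ol, via lithiated sulfoximine 9 (not isolated)
Conditions: 8, n-BuLi, THF, 0 °C; then 7, −78 °C; H2O quench; silica gel chromatography (separation of the two diastereomeric carbinols)
Reagents that add atoms: none
Why: Sulfoximine carbanion addition to a ketone (first half of the Johnson methylenation with resolution): the nucleophile should attack C2 from the face of the C7 methylene bridge, away from the gem-dimethyl bridge, so each ketone enantiomer gives one carbinol, and because sulfur is a single enantiomer the two carbinols are diastereomers that are parted on silica gel, which fixes the absolute configuration at C1 and C5.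

Step 5
Reactants: 10 β-hydroxysulfoximine
Product: 11 (1R,5R)-(+)-β-pinene
Conditions: Al/Hg, AcOH, THF–H2O, rt; extraction into pentane, careful distillation
Reagents that add atoms: none
Why: Reductive elimination of a β-hydroxysulfoximine (second half of the Johnson methylenation): two-electron reduction cleaves the C–S bond and expels hydroxide to give the exocyclic alkene under weakly acidic conditions that should not isomerise the pinene, with C1 and C5 untouched.

Step 6
Reactants: 12 1-(2,4,6-trihydroxyphenyl)ethanone
Product: 13 2-acetyl-4,4,6,6-tetramethylcyclohexane-1,3,5-trione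
Conditions: MeI, NaOMe, MeOH, reflux
Reagents that add atoms: iodomethane, CI
Why: Exhaustive dearomatising C-methylation of an acylphloroglucinol: the acyl group blocks one ring carbon and keeps the others nucleophilic, so four methyl groups should end up as two gem-dimethyl pairs, and no stereocentre is formed.

Step 7
Reactants: 13 2-acetyl-4,4,6,6-tetramethylcyclohexane-1,3,5-trione
Product: 14 2,2,4,4-tetramethylcyclohexane-1,3,5-trione (syncarpic acid)
Conditions: 6 M HCl (aq), reflux
Reagents that add atoms: none
Why: Acid-promoted retro-Claisen deacylation of a 2-acyl-1,3-dione: water adds to the exocyclic acetyl carbonyl and the stabilised triketone enol leaves, while the quaternary carbons are inert.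

Step 8
Reactants: 11 (+)-β-pinene (excess); 14 syncarpic acid (added slowly); 15 2-methylpropanal (isobutyraldehyde)
Product: 17 (1S,2S,4'R,5R)-6,6,6',6',8',8'-hexamethyl-4'-(propan-2-yl)-3',4'-dihydrospiro[bicyclo[3.1.1]heptane-2,2'-chromene]-5',7'(6'H,8'H)-dione, via enetrione 16 (not isolated)
Conditions: ethylenediammonium diacetate (10 mol %), 4 Å MS, toluene, 80 °C, sealed tube; chromatography
Reagents that add atoms: none
Why: Tietze domino Knoevenagel/inverse-electron-demand hetero-Diels–Alder reaction: 14 and 15 condense to heterodiene 16, whose O=C–C=C unit adds across the exocyclic alkene of 11 with oxygen bonding to the more substituted C2, the gem-dimethyl bridge blocks one alkene face so that oxygen arrives syn to C7 (2S), and C4' is fixed by the face of 16 that is presented (triketone ring over bridgehead C1 gives 4'R), so 17 should form beside its C4' epimer and is separated by chromatography.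

**Compound list**
1 | 1-chloro-3-methylbut-2-ene | CC(C)=CCCl | starting material
2 | tributyl(vinyl)stannane | C=C[Sn](CCCC)(CCCC)CCCC | starting material
3 | 6-methylhepta-1,5-dien-3-one | C=CC(=O)CC=C(C)C | intermediate
4 | (±)-5,5-dimethylbicyclo[2.1.1]hexan-2-one, (1S,4S) enantiomer drawn | O=C1C[C@@H]2C[C@H]1C2(C)C | intermediate
5 | (±)-6,6-dimethyl-3-(trimethylsilyl)bicyclo[3.1.1]heptan-2-one, C3 epimers | O=C1C([Si](C)(C)C)C[C@@H]2C[C@H]1C2(C)C | intermediate
6 | (±)-[(6,6-dimethylbicyclo[3.1.1]hept-2-en-2-yl)oxy]trimethylsilane | C[Si](C)(C)OC1=CC[C@@H]2C[C@H]1C2(C)C | intermediate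
7 | (±)-6,6-dimethylbicyclo[3.1.1]heptan-2-one (nopinone), (1S,5R) enantiomer drawn | O=C1CC[C@@H]2C[C@H]1C2(C)C | intermediate
8 | (S)-N,S-dimethyl-S-phenylsulfoximine | CN=[S@@](C)(=O)c1ccccc1 | starting material
9 | (S)-S-(lithiomethyl)-N-methyl-S-phenylsulfoximine | CN=[S@@](C[Li])(=O)c1ccccc1 | intermediate
10 | (1S,2S,5R)-6,6-dimethyl-2-{[(S)-N-methyl-S-phenylsulfonimidoyl]methyl}bicyclo[3.1.1]heptan-2-ol | CN=[S@@](C[C@]1(O)CC[C@@H]2C[C@H]1C2(C)C)(=O)c1ccccc1 | intermediate
11 | (1R,5R)-6,6-dimethyl-2-methylidenebicyclo[3.1.1]heptane, (+)-β-pinene | C=C1CC[C@@H]2C[C@H]1C2(C)C | intermediate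
12 | 1-(2,4,6-trihydroxyphenyl)ethanone | CC(=O)c1c(O)cc(O)cc1O | starting material
13 | 2-acetyl-4,4,6,6-tetramethylcyclohexane-1,3,5-trione (triketo tautomer) | CC(=O)C1C(=O)C(C)(C)C(=O)C(C)(C)C1=O | intermediate
14 | 2,2,4,4-tetramethylcyclohexane-1,3,5-trione, syncarpic acid (triketo tautomer) | O=C1CC(=O)C(C)(C)C(=O)C1(C)C | intermediate
15 | 2-methylpropanal | CC(C)C=O | starting material
16 | 2,2,4,4-tetramethyl-6-(2-methylpropylidene)cyclohexane-1,3,5-trione | CC(C)C=C1C(=O)C(C)(C)C(=O)C(C)(C)C1=O | intermediate
17 | (1S,2S,4'R,5R)-6,6,6',6',8',8'-hexamethyl-4'-(propan-2-yl)-3',4'-dihydrospiro[bicyclo[3.1.1]heptane-2,2'-chromene]-5',7'(6'H,8'H)-dione | CC(C)[C@H]1C[C@]2(CC[C@@H]3C[C@H]2C3(C)C)OC2=C1C(=O)C(C)(C)C(=O)C2(C)C | target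

Total step count: 8. Longest linear sequence: 6 (steps 1, 2, 3, 4, 5, 8).

**Steps most likely to fail**

Step 3. The bridgehead carbon may migrate in competition, which would place the carbonyl in the middle of the three-carbon bridge. The diazonium adduct may also close to a spiro-epoxide, or a second insertion may occur.

The fallback keeps the five-to-six enlargement but makes the site of insertion structural rather than kinetic. It sets out from 4 and returns at 7.
- LDA then TMSCl should give the only possible, non-bridgehead enol ether, [(5,5-dimethylbicyclo[2.1.1]hex-2-en-2-yl)oxy]trimethylsilane F1.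
- Furukawa cyclopropanation (Et2Zn, CH2I2, CH2Cl2) from the face of the CH2 bridge should give the siloxycyclopropane [(6,6-dimethyltricyclo[3.1.1.0(2,4)]heptan-2-yl)oxy]trimethylsilane F2.
- Ito–Saegusa ring enlargement (FeCl3, DMF, 0 °C) cleaves the internal cyclopropane bond oxidatively to 4-chloro-6,6-dimethylbicyclo[3.1.1]heptan-2-one F3.
- NaOAc in MeOH eliminates to 6,6-dimethylbicyclo[3.1.1]hept-3-en-2-one F4.
- H2 over Pd/C gives 7.

Step 8. There may be poor control over which face of the heterodiene is used, so the C4' epimer could dominate. Competing processes are the Alder-ene reaction of the allylic C3–H of the pinene and Michael addition of a second molecule of 14 to 16.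

The fallback replaces substrate control with catalyst control. It sets out from 14 and 15 and returns at 17.
- Heterodiene 16 is first made on its own (catalytic L-proline, CH2Cl2, 4 Å MS) and freed from 14.
- 16 is then combined with 11 at −20 °C in CH2Cl2 in the presence of the divalent copper complex Cu(OTf)2/tBu-bis(oxazoline). This complex chelates the two carbonyl oxygens that flank the alkylidene carbon and shields one face of 16.
- The ligand antipode that leaves open the face leading to 4'R is chosen.
- Any ene adduct is closed to the same spiro ether with a mild Brønsted acid, since oxygen again attacks C2 anti to the gem-dimethyl bridge.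

Step 4. The basic sulfoximine anion may enolise the hindered ketone, and the two carbinols may not separate well enough on silica gel.

The fallback separates resolution and methylenation. It sets out from 7 and returns at 11.
- NaBH4 in MeOH delivers hydride anti to the gem-dimethyl bridge and gives (±)-6,6-dimethylbicyclo[3.1.1]heptan-2-ol (OH syn to the gem-dimethyl bridge) F5.
- Lipase-catalysed acylation (CAL-B, vinyl acetate, MTBE) should, by the Kazlauskas rule, leave (1S,2S,5R)-6,6-dimethylbicyclo[3.1.1]heptan-2-ol F6 unreacted and convert its antipode into (1R,2R,5S)-6,6-dimethylbicyclo[3.1.1]heptan-2-yl acetate F7, which is removed.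
- Dess–Martin oxidation of F6 gives (1S,5R)-(−)-nopinone F8.
- Wittig methylenation (Ph3P=CH2, THF) gives 11.

**Further compounds**
F1 | step 3 | (±)-[(5,5-dimethylbicyclo[2.1.1]hex-2-en-2-yl)oxy]trimethylsilane | C[Si](C)(C)OC1=C[C@@H]2C[C@H]1C2(C)C
F2 | step 3 | (±)-[(6,6-dimethyltricyclo[3.1.1.0(2,4)]heptan-2-yl)oxy]trimethylsilane | C[Si](C)(C)O[C@@]12C[C@@H]1[C@@H]3C[C@H]2C3(C)C
F3 | step 3 | (±)-4-chloro-6,6-dimethylbicyclo[3.1.1]heptan-2-one, C4 epimers | O=C1CC(Cl)[C@@H]2C[C@H]1C2(C)C
F4 | step 3 | (±)-6,6-dimethylbicyclo[3.1.1]hept-3-en-2-one | O=C1C=C[C@@H]2C[C@H]1C2(C)C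
F5 | step 4 | (±)-6,6-dimethylbicyclo[3.1.1]heptan-2-ol, OH syn to the gem-dimethyl bridge, (1S,2S,5R) enantiomer drawn | O[C@H]1CC[C@@H]2C[C@H]1C2(C)C
F6 | step 4 | (1S,2S,5R)-6,6-dimethylbicyclo[3.1.1]heptan-2-ol, single enantiomer | O[C@H]1CC[C@@H]2C[C@H]1C2(C)C
F7 | step 4 | (1R,2R,5S)-6,6-dimethylbicyclo[3.1.1]heptan-2-yl acetate | CC(=O)O[C@@H]1CC[C@H]2C[C@@H]1C2(C)C
F8 | step 4 | (1S,5R)-6,6-dimethylbicyclo[3.1.1]heptan-2-one, (−)-nopinone | O=C1CC[C@@H]2C[C@H]1C2(C)C
F0 | step 8 | none | none
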